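**Compound numbering used throughout:** 1–20 as defined in the steps and in the compound list; primed atoms belong to unit B.

## Analysis of the target

The target 20, 6-[(6,7-dihydroxy-2-oxo-2H-chromen-5-yl)oxy]-7-hydroxy-2H-chromen-2-one, consists of two coumarin units joined by one diaryl ether oxygen between C6 of unit A (7-hydroxycoumarin part) and C5' of unit B (6,7-dihydroxycoumarin part). It has no stereocenter, and rotation about the ether bonds is expected to be free, so no stereochemical element has to be controlled. The sensitive groups are the C6'/C7' catechol (easily oxidised to an ortho-quinone), the two lactones (opened by hydroxide or alkoxide) and the C3=C4 and C3'=C4' bonds (Michael acceptors, photoreactive). The difficulty is ring B: C4a', C5', C6', C7' and C8a' all carry substituents and only C8' carries hydrogen. The ether oxygen at C5' is flanked by C4a' and by the oxygen at C6', so a late aryl–oxygen coupling there is hindered on both sides. Electrophilic substitution of a 6,7-dioxygenated coumarin does not distinguish C5' from C8'. The strategy rests on the substitution pattern of ring B: oxygen at C8a', carbon at C4a', the aryloxy group at C5' (meta to C8a', with C4a' between them), vicinal oxygens at C6' and C7', hydrogen at C8'. This is the pattern that an oxygen-substituted alkyne and a 2,3-dioxygenated cyclobutenone give when they are merged into a phenol.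

## Retrosynthetic reasoning

**20 from 19.** The three O–CH3 bonds are cut last. Methyl ethers are chosen because the two oxygenated building blocks 3 and 6 already carry them, and because diaryl ether and lactones withstand Lewis-acid ether cleavage. The catechol stays masked until the end.

**19 from 15 and 16.** The pyranone ring of unit B is opened at C3'=C4' and O1'–C2'. This leads to salicylaldehyde 15, whose phenol oxygen is O1' and whose formyl carbon is C4', and to the two-carbon ylide 16. The forward reaction is an olefination followed by E/Z isomerisation and lactonisation (17, 18). The aldehyde of 15 is carried through the ring-forming step as the acetal 14, because a free alkynyl aldehyde would be an acceptor and not a nucleophilic alkyne.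

**14 from 5 and 9.** Ring B is cut at C8a'–C4a', C5'–C6' and C8a'–C8'. The fragments are ynol ether 5, which supplies C4a' and C5' together with the ether oxygen and all of unit A, and cyclobutenone 9, which supplies C6', C7', C8' and C8a'. The forward reaction has to open 9 to vinylketene 10, join it regioselectively to 5 (11), and reorganise through 12 and 13 to the phenol. All five substituents of ring B are then fixed by connectivity, not by directing effects.

**5 from 3 and 2, and 2 from 1.** The O6–C(sp) bond is cut. It is formed as an O–C(sp2) bond between phenol 3 and dibromoalkene 2 to give 4, and dehydrobromination then unveils the triple bond. The hindered C5'–O bond of the target is thus made at an unhindered vinylic carbon before ring B exists. Compound 2 comes from aldehyde 1 by dibromomethylenation.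

**9 from 6.** The C4–O bond of 7 is removed reductively by way of acetate 8, and 7 is the mono-reduction product of squarate 6. The four-membered ring and both methoxy groups are bought.

## Alternatives that were turned down

**Alternative 1:** Both lactone oxygens are traced back to ketones, so the disconnection inserts O1 and O1' into the aryl–carbonyl bonds of bis(1-indanone) A2. The forward key step is a twofold Baeyer–Villiger oxidation of A2 with a peracid, with aryl migration at each ketone, to the bis(3,4-dihydrocoumarin) A1.
- For: both halves are treated alike in one operation. The migrating carbons are para to an oxygen donor (C8a to O6, C8a' to O6'), which favours aryl migration. The indanones come from Friedel–Crafts closures of predictable regiochemistry.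
- Against: A1 is at the wrong oxidation level, so both C3–C4 bonds must be dehydrogenated afterwards, after the side chains were first saturated. The trioxygenated ring B is itself a substrate for peracid. The diaryl ether of A2 must still be made by coupling at the hindered position.
- Comparison: each step is textbook chemistry, which the chosen route cannot claim for its key step. The alternative is longer, however, and leaves the central difficulty untouched. The chosen route forms the ether bond at a vinylic carbon and builds ring B around it.

**Alternative 2:** The two O1–C8a bonds are cut to give the bis-(E)-cinnamic acid A4. The forward key step is a double photocatalytic aerobic C–H lactonisation (flavin sensitiser, visible light) to A3, which is the same compound as 19.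
- For: this is the shortest route on paper. A4 is a few steps from a diaryl ether dialdehyde, and on step economy it is clearly stronger than the chosen route. The free ortho position of ring B is unique and para to O6'.
- Against: ring A offers two different ortho C–H positions, the one that becomes C8a and the one flanked by the aryloxy group, and neither is ortho or para to the methoxy donor, so site control is not built into the substrate. Two oxidative cyclisations must both succeed on one molecule. The fully oxygenated ring B and the product coumarins are themselves oxidisable and photoreactive. The hindered ether bond again comes from an Ullmann-type coupling.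
- Comparison: the chosen route is longer but fixes every position of ring B by connectivity and needs no site-selective C–H oxidation.

**Alternative 3:** Ring A is cut at C5–C6 and C4a–C8a into the bis-silyloxy diene A6 and methyl propiolate A7. The forward key step is a [4+2] cycloaddition followed by aromatisation with loss of the methoxy group, giving resorcylate A5.
- For: ring A is formed regiospecifically with both oxygens free, so ring A needs no demethylation. On protecting-group economy for unit A this is better than the chosen route.
- Against: it constructs the easy ring, which is bought as 3 in the chosen route, and presupposes the hard one, since A6 derives from 5-hydroxy-6,7-dimethoxycoumarin A8 with its C5' oxygen already differentiated. Enolisation and silylation to A6 use amide base in the presence of the lactone. The electron-rich diene can add to C3'=C4'. The ester of A5 must be brought to the aldehyde level before the pyranone can be closed.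
- Comparison: the chosen route puts its risk into the crowded ring, where the structural problem lies.

Key step: step 7

Remark: aldehyde 1 is sold as an aqueous solution and is assumed to be dried before step 1 (extraction into CH2Cl2, MgSO4, 4 Å sieves); 7, 8 and 11 are racemic, which is without consequence for an achiral target.

## Route

**Step 1**
Reactants: 1 2,2-dimethoxyacetaldehyde
Product: 2 1,1-dibromo-3,3-dimethoxyprop-1-ene
Conditions: CBr4, PPh3, Et3N, CH2Cl2, 0 °C
Reagents that add atoms: carbon tetrabromide, BrC(Br)(Br)Br
Why: Ramirez dibromomethylenation (first stage of the Corey–Fuchs sequence) of an unhindered aldehyde. Et3N buffers the medium so that the acetal survives.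

**Step 2**
Reactants: 2 1,1-dibromo-3,3-dimethoxyprop-1-ene; 3 isoscopoletin (6-hydroxy-7-methoxy-2H-chromen-2-one)
Product: 4 (Z)-6-[(1-bromo-3,3-dimethoxyprop-1-en-1-yl)oxy]-7-methoxy-2H-chromen-2-one
Conditions: CuI (10 mol%), 2,2'-bipyridine (20 mol%), K3PO4, PhMe, 110 °C
Reagents that add atoms: none
Why: Copper-catalysed Ullmann-type vinylation of a phenol with a 1,1-dibromoalkene. The C–Br bond trans to the alkene substituent reacts, so one bromine is replaced and the (Z)-bromo enol ether results. The mild phosphate base leaves the lactone closed.

**Step 3**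
Reactants: 4 (Z)-6-[(1-bromo-3,3-dimethoxyprop-1-en-1-yl)oxy]-7-methoxy-2H-chromen-2-one
Product: 5 6-[(3,3-dimethoxyprop-1-yn-1-yl)oxy]-7-methoxy-2H-chromen-2-one
Conditions: KOtBu, THF, −40 → 0 °C
Reagents that add atoms: none
Why: E2 dehydrobromination of a 1-bromo enol ether to an ynol ether. In the (Z)-isomer H and Br are anti, so the elimination should be fast at low temperature, where the hindered alkoxide spares the lactone.

**Step 4**
Reactants: 6 dimethyl squarate (3,4-dimethoxycyclobut-3-ene-1,2-dione)
Product: 7 4-hydroxy-2,3-dimethoxycyclobut-2-en-1-one (racemic)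
Conditions: LiAlH(OtBu)3, THF, −78 → −20 °C; aq. NH4Cl
Reagents that add atoms: none
Why: Selective 1,2-reduction of one squarate carbonyl by a bulky hydride. The remaining carbonyl becomes part of a vinylogous ester and is not reduced further.

**Step 5**
Reactants: 7 4-hydroxy-2,3-dimethoxycyclobut-2-en-1-one
Product: 8 2,3-dimethoxy-4-oxocyclobut-2-en-1-yl acetate (racemic)
Conditions: Ac2O, pyridine, DMAP (cat.), CH2Cl2, 0 °C
Reagents that add atoms: acetic anhydride, CC(=O)OC(C)=O
Why: O-Acylation of a secondary alcohol under basic conditions. Acid is avoided because ionisation of the C4–O bond leads to loss of a methoxy group.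

**Step 6**
Reactants: 8 2,3-dimethoxy-4-oxocyclobut-2-en-1-yl acetate
Product: 9 2,3-dimethoxycyclobut-2-en-1-one
Conditions: SmI2, THF/MeOH, −78 °C
Reagents that add atoms: none
Why: Reductive cleavage of an alpha-acetoxy ketone by SmI2 (two single-electron transfers, loss of acetate, protonation by MeOH). Protonation is expected at C4, the terminus not destabilised by a methoxy lone pair, which keeps the fully substituted enol ether. Zinc dehalogenation of 4-halocyclobutenones shows that reductive cleavage next to a cyclobutenone carbonyl is viable.

**Step 7**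
Reactants: 5 6-[(3,3-dimethoxyprop-1-yn-1-yl)oxy]-7-methoxy-2H-chromen-2-one; 9 2,3-dimethoxycyclobut-2-en-1-one
Product: 14 6-[2-(dimethoxymethyl)-3-hydroxy-5,6-dimethoxyphenoxy]-7-methoxy-2H-chromen-2-one, via 1,2-dimethoxyvinylketene 10 (not isolated), via 4-vinylcyclobutenone 11 (not isolated), via (Z)-dienylketene 12 (not isolated), via cyclohexa-2,4-dienone 13 (not isolated)
Conditions: PhMe, 130 °C, sealed tube, 9 added slowly
Reagents that add atoms: none
Why: Proposed new method: thermal 4-pi electrocyclic opening of 9 gives vinylketene 10, whose carbonyl carbon is attacked by the nucleophilic, acetal-bearing carbon of ynol ether 5 in a [2+2] cycloaddition that forms C8a'–C4a' and C5'–C6' and gives cyclobutenone 11. On 4-pi opening of 11 the methoxy group on the sp3 carbon rotates outward, as donor substituents do, so the methoxyvinyl group turns inward and the (Z)-dienylketene 12 results. Ring B then closes by thermal disrotatory 6-pi electrocyclisation of 12 (C8a'–C8'), and dienone 13 tautomerises to phenol 14. The closest known reaction type is the Danheiser benzannulation of alkyl- and aryl-substituted cyclobutenones with alkoxy- and silyloxyalkynes; the pairing of a 2,3-dialkoxycyclobutenone with an aryl ynol ether has not been shown. No stereocenter remains, since that of 11 is lost on ring opening. The step needs regioselectivity in the [2+2] event, and the polarisation of the ynol ether by its oxygen secures it, placing the aryloxy group at C5' and the acetal carbon at C4a'. The aryl ynol ether has no hydrogen beta to oxygen on its O-substituent, so it cannot fragment by a retro-ene path at the temperature that the donor-stabilised cyclobutenone needs; slow addition keeps the ketene concentration low.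

**Step 8**
Reactants: 14 6-[2-(dimethoxymethyl)-3-hydroxy-5,6-dimethoxyphenoxy]-7-methoxy-2H-chromen-2-one
Product: 15 6-(2-formyl-3-hydroxy-5,6-dimethoxyphenoxy)-7-methoxy-2H-chromen-2-one
Conditions: 1 M HCl, THF, 23 °C
Reagents that add atoms: water, O
Why: Acid hydrolysis of a dimethyl acetal to the aldehyde. Aryl ethers and the lactone are stable to dilute acid at room temperature.

**Step 9**
Reactants: 15 6-(2-formyl-3-hydroxy-5,6-dimethoxyphenoxy)-7-methoxy-2H-chromen-2-one; 16 ethyl (triphenylphosphoranylidene)acetate
Product: 19 6-[(6,7-dimethoxy-2-oxo-2H-chromen-5-yl)oxy]-7-methoxy-2H-chromen-2-one, via (E)-cinnamate ester 17 (not isolated), via (Z)-cinnamate ester 18 (not isolated)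
Conditions: PhNEt2, 215 °C
Reagents that add atoms: none
Why: Wittig olefination of a salicylaldehyde with a stabilised ylide at high temperature, the classical one-pot coumarin synthesis. The (E)-ester isomerises thermally, and the (Z)-ester lactonises onto the ortho-phenol with loss of the ethoxy group.

**Step 10**
Reactants: 19 6-[(6,7-dimethoxy-2-oxo-2H-chromen-5-yl)oxy]-7-methoxy-2H-chromen-2-one
Product: 20 6-[(6,7-dihydroxy-2-oxo-2H-chromen-5-yl)oxy]-7-hydroxy-2H-chromen-2-one
Conditions: BBr3, CH2Cl2, −78 → 23 °C; then MeOH, H2O (under argon)
Reagents that add atoms: none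
Why: Lewis-acid cleavage of aryl methyl ethers by BBr3, with bromide attacking the O-methyl carbon of each boron–ether adduct. The diaryl ether has no sp3 carbon to attack, and the lactones are not cleaved.

## Compound list

1 | 2,2-dimethoxyacetaldehyde | COC(OC)C=O | starting material
2 | 1,1-dibromo-3,3-dimethoxyprop-1-ene | COC(OC)C=C(Br)Br | intermediate
3 | isoscopoletin (6-hydroxy-7-methoxy-2H-chromen-2-one) | COc1cc2oc(=O)ccc2cc1O | starting material
4 | (Z)-6-[(1-bromo-3,3-dimethoxyprop-1-en-1-yl)oxy]-7-methoxy-2H-chromen-2-one | COC(OC)/C=C(\Br)Oc1cc2ccc(=O)oc2cc1OC | intermediate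
5 | 6-[(3,3-dimethoxyprop-1-yn-1-yl)oxy]-7-methoxy-2H-chromen-2-one | COC(OC)C#COc1cc2ccc(=O)oc2cc1OC | intermediate
6 | dimethyl squarate (3,4-dimethoxycyclobut-3-ene-1,2-dione) | COC1=C(OC)C(=O)C1=O | starting material
7 | 4-hydroxy-2,3-dimethoxycyclobut-2-en-1-one (racemic) | COC1=C(OC)C(=O)C1O | intermediate
8 | 2,3-dimethoxy-4-oxocyclobut-2-en-1-yl acetate (racemic) | COC1=C(OC)C(=O)C1OC(C)=O | intermediate
9 | 2,3-dimethoxycyclobut-2-en-1-one | COC1=C(OC)C(=O)C1 | intermediate
10 | 2,3-dimethoxybuta-1,3-dien-1-one (1,2-dimethoxyvinylketene) | O=C=C(OC)C(OC)=C | intermediate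
11 | 6-{[2-(dimethoxymethyl)-4-methoxy-4-(1-methoxyethenyl)-3-oxocyclobut-1-en-1-yl]oxy}-7-methoxy-2H-chromen-2-one (racemic) | COC(OC)C1=C(Oc2cc3ccc(=O)oc3cc2OC)C(OC)(C(OC)=C)C1=O | intermediate
12 | (3Z)-2-(dimethoxymethyl)-4,5-dimethoxy-3-[(7-methoxy-2-oxo-2H-chromen-6-yl)oxy]hexa-1,3,5-trien-1-one | O=C=C(C(OC)OC)/C(Oc1cc2ccc(=O)oc2cc1OC)=C(\C(OC)=C)OC | intermediate
13 | 6-{[2-(dimethoxymethyl)-5,6-dimethoxy-3-oxocyclohexa-1,5-dien-1-yl]oxy}-7-methoxy-2H-chromen-2-one | COC(OC)C1=C(Oc2cc3ccc(=O)oc3cc2OC)C(OC)=C(OC)CC1=O | intermediate
14 | 6-[2-(dimethoxymethyl)-3-hydroxy-5,6-dimethoxyphenoxy]-7-methoxy-2H-chromen-2-one | COC(OC)c1c(O)cc(OC)c(OC)c1Oc1cc2ccc(=O)oc2cc1OC | intermediate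
15 | 6-(2-formyl-3-hydroxy-5,6-dimethoxyphenoxy)-7-methoxy-2H-chromen-2-one | O=Cc1c(O)cc(OC)c(OC)c1Oc1cc2ccc(=O)oc2cc1OC | intermediate
16 | ethyl (triphenylphosphoranylidene)acetate | CCOC(=O)C=P(c1ccccc1)(c1ccccc1)c1ccccc1 | starting material
17 | ethyl (E)-3-{2-hydroxy-4,5-dimethoxy-6-[(7-methoxy-2-oxo-2H-chromen-6-yl)oxy]phenyl}prop-2-enoate | CCOC(=O)/C=C/c1c(O)cc(OC)c(OC)c1Oc1cc2ccc(=O)oc2cc1OC | intermediate
18 | ethyl (Z)-3-{2-hydroxy-4,5-dimethoxy-6-[(7-methoxy-2-oxo-2H-chromen-6-yl)oxy]phenyl}prop-2-enoate | CCOC(=O)/C=C\c1c(O)cc(OC)c(OC)c1Oc1cc2ccc(=O)oc2cc1OC | intermediate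
19 | 6-[(6,7-dimethoxy-2-oxo-2H-chromen-5-yl)oxy]-7-methoxy-2H-chromen-2-one | COc1cc2oc(=O)ccc2cc1Oc1c(OC)c(OC)cc2oc(=O)ccc12 | intermediate
20 | 6-[(6,7-dihydroxy-2-oxo-2H-chromen-5-yl)oxy]-7-hydroxy-2H-chromen-2-one | O=c1ccc2cc(Oc3c(O)c(O)cc4oc(=O)ccc34)c(O)cc2o1 | target

## Step count and least certain steps

Total: 10 steps. Longest linear sequence: 7 steps (steps 1, 2, 3, 7, 8, 9, 10); the cyclobutenone branch (steps 4, 5, 6) joins at step 7 and gives a sequence of the same length.

**Step 7 (key step, proposed new method).**
- What may go wrong: the ring opening of 9 may be too slow, because the C3 methoxy group stabilises the cyclobutenone as a vinylogous ester and C4 carries no substituent that lowers the barrier. At the higher temperature then required, ketene dimerisation, acylation of the new phenol by the ketene, or loss of methanol from the ortho-hydroxy acetal can compete. The aryl ynol ether is also a weaker nucleophile than the alkyl ynol ethers usually employed.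
- Fallback (known chemistry, from 3, back at 19): 3 is coupled with commercial 2-bromo-3,4-dimethoxybenzaldehyde (CuI, N,N-dimethylglycine, Cs2CO3, dioxane, 90 °C; the ortho-formyl group activates the bromide) to give 6-(6-formyl-2,3-dimethoxyphenoxy)-7-methoxy-2H-chromen-2-one F1. Knoevenagel–Doebner condensation with malonic acid (pyridine, piperidine, 100 °C) gives (E)-3-{3,4-dimethoxy-2-[(7-methoxy-2-oxo-2H-chromen-6-yl)oxy]phenyl}prop-2-enoic acid F2. Flavin-photocatalysed aerobic lactonisation (riboflavin, blue light, O2, MeCN/MeOH) onto the only free ortho position, which is para to a methoxy group, gives 19.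

**Step 6.**
- What may go wrong: hydrogen may be delivered to the methoxy-bearing terminus of the delocalised three-carbon intermediate instead of to C4, or the reduced species may couple, because the enolate of a cyclobutenone is poorly stabilised. Anhydrous acid should equilibrate the enol ether isomers towards the more substituted one by C-protonation and deprotonation.
- Fallback (from 7, back at 9): radical deoxygenation. 7 is converted with phenyl chlorothionoformate and pyridine into O-(2,3-dimethoxy-4-oxocyclobut-2-en-1-yl) O-phenyl carbonothioate F3. Barton–McCombie reduction (Bu3SnH, AIBN, PhMe, 80 °C), with hydrogen-atom transfer to the unhindered C4 terminus, gives 9.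

**Step 3.**
- What may go wrong: alkoxide may open the lactone or add to C3=C4 faster than it eliminates, or the propargylic acetal may isomerise under base.
- Fallback (from 3, back at 5; it also bypasses step 2): 3 is O-alkylated with commercial 1-bromo-3,3-dimethoxypropan-2-one (K2CO3, acetone) to give 6-(3,3-dimethoxy-2-oxopropoxy)-7-methoxy-2H-chromen-2-one F4. Chelation-controlled enolisation and triflation (LiHMDS, PhNTf2, THF, −78 °C) give (Z)-3,3-dimethoxy-1-[(7-methoxy-2-oxo-2H-chromen-6-yl)oxy]prop-1-en-2-yl trifluoromethanesulfonate F5. The better leaving group allows anti elimination with KOtBu at −78 °C, a temperature the lactone should tolerate, to give 5.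

**Step 9.**
- What may go wrong: the aldehyde is flanked by two ortho substituents, so olefination may stall, or the (E)-ester may fail to isomerise and lactonise before thermal degradation sets in.
- Fallback (from 15, back at 19): Knoevenagel condensation of 15 with Meldrum's acid (piperidinium acetate, EtOH, reflux) closes the lactone directly and gives 6,7-dimethoxy-5-[(7-methoxy-2-oxo-2H-chromen-6-yl)oxy]-2-oxo-2H-chromene-3-carboxylic acid F6. Decarboxylation (Cu powder, quinoline, 200 °C) gives 19.

## Further compounds

F1 | step 7 | 6-(6-formyl-2,3-dimethoxyphenoxy)-7-methoxy-2H-chromen-2-one | O=Cc1ccc(OC)c(OC)c1Oc1cc2ccc(=O)oc2cc1OC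
F2 | step 7 | (E)-3-{3,4-dimethoxy-2-[(7-methoxy-2-oxo-2H-chromen-6-yl)oxy]phenyl}prop-2-enoic acid | OC(=O)/C=C/c1ccc(OC)c(OC)c1Oc1cc2ccc(=O)oc2cc1OC
F3 | step 6 | O-(2,3-dimethoxy-4-oxocyclobut-2-en-1-yl) O-phenyl carbonothioate (racemic) | COC1=C(OC)C(=O)C1OC(=S)Oc1ccccc1
F4 | step 3 | 6-(3,3-dimethoxy-2-oxopropoxy)-7-methoxy-2H-chromen-2-one | COC(OC)C(=O)COc1cc2ccc(=O)oc2cc1OC
F5 | step 3 | (Z)-3,3-dimethoxy-1-[(7-methoxy-2-oxo-2H-chromen-6-yl)oxy]prop-1-en-2-yl trifluoromethanesulfonate | COC(OC)/C(OS(=O)(=O)C(F)(F)F)=C/Oc1cc2ccc(=O)oc2cc1OC
F6 | step 9 | 6,7-dimethoxy-5-[(7-methoxy-2-oxo-2H-chromen-6-yl)oxy]-2-oxo-2H-chromene-3-carboxylic acid | COc1cc2oc(=O)ccc2cc1Oc1c(OC)c(OC)cc2oc(=O)c(C(=O)O)cc12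
A1 | alternative 1 | 6-[(6,7-dimethoxy-2-oxo-3,4-dihydro-2H-chromen-5-yl)oxy]-7-methoxy-3,4-dihydro-2H-chromen-2-one | COc1cc2OC(=O)CCc2cc1Oc1c(OC)c(OC)cc2OC(=O)CCc12
A2 | alternative 1 | 4-[(6-methoxy-1-oxo-2,3-dihydro-1H-inden-5-yl)oxy]-5,6-dimethoxy-2,3-dihydro-1H-inden-1-one | COc1cc2C(=O)CCc2cc1Oc1c(OC)c(OC)cc2C(=O)CCc12
A3 | alternative 2 | 6-[(6,7-dimethoxy-2-oxo-2H-chromen-5-yl)oxy]-7-methoxy-2H-chromen-2-one | COc1cc2oc(=O)ccc2cc1Oc1c(OC)c(OC)cc2oc(=O)ccc12
A4 | alternative 2 | (E)-3-{2-[5-((E)-2-carboxyethenyl)-2-methoxyphenoxy]-3,4-dimethoxyphenyl}prop-2-enoic acid | COc1ccc(/C=C/C(=O)O)cc1Oc1c(OC)c(OC)ccc1/C=C/C(=O)O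
A5 | alternative 3 | methyl 5-[(6,7-dimethoxy-2-oxo-2H-chromen-5-yl)oxy]-2,4-dihydroxybenzoate | COC(=O)c1cc(Oc2c(OC)c(OC)cc3oc(=O)ccc23)c(O)cc1O
A6 | alternative 3 | 6,7-dimethoxy-5-{[4-methoxy-2,4-bis(trimethylsilyloxy)buta-1,3-dien-1-yl]oxy}-2H-chromen-2-one (double-bond geometry not fixed) | COC(O[Si](C)(C)C)=CC(O[Si](C)(C)C)=COc1c(OC)c(OC)cc2oc(=O)ccc12
A7 | alternative 3 | methyl propiolate | COC(=O)C#C
A8 | alternative 3 | 5-hydroxy-6,7-dimethoxy-2H-chromen-2-one | COc1cc2oc(=O)ccc2c(O)c1OC
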